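**Retrosynthetic overview**
1. Last bonds: the side-chain ester (pyran acetic acid + benzyl-protected hydroxytyrosol, carbodiimide coupling), then global O-debenzylation.
2. The dihydropyran (second and final ring) comes from an α-formyl δ-lactone by acid methanolysis with ring switch (Korte rearrangement); its C6 is introduced by a crossed Claisen condensation with methyl formate.
3. The C4–CH2 bond comes from an intermolecular Michael addition of dimethyl malonate to an enantiopure 5,6-dihydro-2H-pyran-2-one, trans to its neighbouring substituent; the malonate is later trimmed to CH2CO2H.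
4. The δ-lactone (first ring) comes from ring-closing metathesis of the acrylate of a homoallylic alcohol.
5. The key stereodefining C2–C3 bond comes from an intermolecular Evans syn-aldol between the boron dienolate of an N-crotonyl oxazolidinone and acetaldehyde.

Assumption: the SMILES is taken as drawn, i.e. (2R,3R,4S) with Me, CH2OH and CH2CO2R all trans; pyran numbering is O1, C2 (Me), C3 (CH2OH), C4 (CH2CO2R), C5 (CO2Me), C6.

**Route**

Step 1
Reactants: 1 (4S)-4-benzyl-1,3-oxazolidin-2-one; 2 (2E)-but-2-enoyl chloride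
Product: 4 (4S)-4-benzyl-3-[(2E)-but-2-enoyl]-1,3-oxazolidin-2-one, via lithium oxazolidinone salt 3 (not isolated)
Conditions: n-BuLi (1.0 equiv), THF, −78 °C; then 2 (1.1 equiv), −78 → 0 °C
Reagents that add atoms: none
Why: N-acylation of the lithiated oxazolidinone by the acid chloride (imide formation) is fast at low temperature and leaves the E-alkene untouched.

Step 2
Reactants: 4 (4S)-4-benzyl-3-[(2E)-but-2-enoyl]-1,3-oxazolidin-2-one; 5 acetaldehyde
Product: 8 (4S)-4-benzyl-3-[(2S,3R)-2-ethenyl-3-hydroxybutanoyl]-1,3-oxazolidin-2-one, via boron dienolate 6 (not isolated), via boron aldolate 7 (not isolated)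
Conditions: n-Bu2BOTf (1.2 equiv), Et3N (1.4 equiv), CH2Cl2, −78 → 0 °C; MeCHO (3 equiv), −78 → 0 °C; pH 7 buffer, MeOH, 30% H2O2, 0 °C
Reagents that add atoms: none
Why: Evans boron aldol reaction in which γ-deprotonation gives the Z-dienol borinate, which reacts at its α-carbon through a Zimmerman–Traxler chair on the face away from the auxiliary benzyl group, setting the (2S,3R) syn pair that becomes C3 and C2 of the pyran.

Step 3
Reactants: 8 (4S)-4-benzyl-3-[(2S,3R)-2-ethenyl-3-hydroxybutanoyl]-1,3-oxazolidin-2-one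
Product: 9 (4S)-4-benzyl-3-[(2S,3R)-3-[(tert-butyldimethylsilyl)oxy]-2-ethenylbutanoyl]-1,3-oxazolidin-2-one
Conditions: TBSOTf (1.3 equiv), 2,6-lutidine (2 equiv), CH2Cl2, 0 °C
Reagents that add atoms: tert-butyldimethylsilyl trifluoromethanesulfonate, CC(C)(C)[Si](C)(C)OS(=O)(=O)C(F)(F)F
Why: Silyl ether protection of the secondary alcohol blocks retro-aldol and differentiates the two oxygens for the following steps without touching a stereocentre.

Step 4
Reactants: 9 (4S)-4-benzyl-3-[(2S,3R)-3-[(tert-butyldimethylsilyl)oxy]-2-ethenylbutanoyl]-1,3-oxazolidin-2-one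
Product: 10 (2R,3R)-3-[(tert-butyldimethylsilyl)oxy]-2-ethenylbutan-1-ol
Conditions: LiBH4 (2 equiv), MeOH (2 equiv), THF, 0 → 25 °C
Reagents that add atoms: none
Why: Reductive cleavage of the N-acyl oxazolidinone by borohydride gives the primary alcohol and returns the auxiliary, under conditions too weakly basic to epimerise or conjugate the α-vinyl centre.

Step 5
Reactants: 10 (2R,3R)-3-[(tert-butyldimethylsilyl)oxy]-2-ethenylbutan-1-ol
Product: 11 {[(2R,3R)-3-[(benzyloxy)methyl]pent-4-en-2-yl]oxy}(tert-butyl)dimethylsilane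
Conditions: benzyl 2,2,2-trichloroacetimidate (1.5 equiv), TfOH (5 mol %), CH2Cl2/cyclohexane 1:2, 0 → 25 °C
Reagents that add atoms: benzyl 2,2,2-trichloroacetimidate, N=C(OCc1ccccc1)C(Cl)(Cl)Cl
Why: Acid-catalysed O-benzylation with the trichloroacetimidate avoids an alkoxide and therefore the 1,3-silyl migration that a Williamson etherification would risk.

Step 6
Reactants: 11 {[(2R,3R)-3-[(benzyloxy)methyl]pent-4-en-2-yl]oxy}(tert-butyl)dimethylsilane
Product: 12 (2R,3R)-3-[(benzyloxy)methyl]pent-4-en-2-ol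
Conditions: HF (48% aq), MeCN, 25 °C
Reagents that add atoms: none
Why: Fluoride-driven desilylation frees the secondary alcohol while the benzyl ether and alkene are inert.

Step 7
Reactants: 12 (2R,3R)-3-[(benzyloxy)methyl]pent-4-en-2-ol; 13 prop-2-enoyl chloride
Product: 14 (2R,3R)-3-[(benzyloxy)methyl]pent-4-en-2-yl prop-2-enoate
Conditions: 13 (1.5 equiv), i-Pr2NEt (2 equiv), DMAP (5 mol %), CH2Cl2, 0 °C
Reagents that add atoms: none
Why: O-acylation of the secondary alcohol with the acid chloride (esterification, retention at the carbinol carbon) installs the second alkene for ring closure.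

Step 8
Reactants: 14 (2R,3R)-3-[(benzyloxy)methyl]pent-4-en-2-yl prop-2-enoate
Product: 15 (5R,6R)-5-[(benzyloxy)methyl]-6-methyl-5,6-dihydro-2H-pyran-2-one
Conditions: second-generation Grubbs catalyst RuCl2(=CHPh)(H2IMes)(PCy3) (5 mol %), CH2Cl2 (5 mM), 40 °C
Reagents that add atoms: none
Why: Ring-closing olefin metathesis of the acrylate and the terminal vinyl group forms the six-membered unsaturated lactone (ring A, the first ring) with loss of ethene and without involving either stereocentre.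

Step 9
Reactants: 15 (5R,6R)-5-[(benzyloxy)methyl]-6-methyl-5,6-dihydro-2H-pyran-2-one; 16 dimethyl propanedioate
Product: 17 dimethyl 2-[(2R,3R,4R)-3-[(benzyloxy)methyl]-2-methyl-6-oxooxan-4-yl]propanedioate
Conditions: 16 (2 equiv), NaH (0.3 equiv), THF, 0 → 25 °C; aq NH4Cl
Reagents that add atoms: none
Why: Intermolecular Michael addition of the soft malonate anion to the lactone enoate occurs anti to the adjacent CH2OBn group and is reversible, so the all-equatorial 4,5-trans adduct is both the kinetic and the thermodynamic product, which sets the future C4.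

Step 10
Reactants: 17 dimethyl 2-[(2R,3R,4R)-3-[(benzyloxy)methyl]-2-methyl-6-oxooxan-4-yl]propanedioate; 18 methyl formate
Product: 20 dimethyl 2-[(2R,3R,4R)-3-[(benzyloxy)methyl]-5-(hydroxymethylidene)-2-methyl-6-oxooxan-4-yl]propanedioate, via disodium bis-enolate 19 (not isolated)
Conditions: NaH (3.5 equiv), 18 (10 equiv), MeOH (0.1 equiv), THF, 0 → 25 °C; cold 1 M HCl to pH 3
Reagents that add atoms: none
Why: Crossed Claisen condensation in which the more acidic malonate C–H is deprotonated first and so protected as its enolate, leaving the lactone α-CH2 as the only site that can be formylated productively.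

Step 11
Reactants: 20 dimethyl 2-[(2R,3R,4R)-3-[(benzyloxy)methyl]-5-(hydroxymethylidene)-2-methyl-6-oxooxan-4-yl]propanedioate
Product: 22 dimethyl 2-[(2R,3R,4R)-3-[(benzyloxy)methyl]-5-(methoxycarbonyl)-2-methyl-3,4-dihydro-2H-pyran-4-yl]propanedioate, via cyclic methyl acetal 21 (not isolated)
Conditions: HCl (1.25 M in MeOH), 0 → 25 °C, 16 h; evaporate; TsOH·H2O (5 mol %), toluene, 90 °C
Reagents that add atoms: methanol, CO
Why: Korte rearrangement in which acid methanolysis opens the lactone to the methyl ester, the freed C2 hydroxyl closes on the formyl carbon as a cyclic acetal, and acid-catalysed loss of methanol gives the conjugated β-alkoxyacrylate (ring B, the dihydropyran) with no stereocentre involved.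

Step 12
Reactants: 22 dimethyl 2-[(2R,3R,4R)-3-[(benzyloxy)methyl]-5-(methoxycarbonyl)-2-methyl-3,4-dihydro-2H-pyran-4-yl]propanedioate
Product: 23 methyl (2R,3R,4S)-3-[(benzyloxy)methyl]-4-(2-methoxy-2-oxoethyl)-2-methyl-3,4-dihydro-2H-pyran-5-carboxylate
Conditions: LiCl (3 equiv), H2O (3 equiv), DMSO, 140 °C
Reagents that add atoms: none
Why: Krapcho dealkoxycarbonylation removes one ester of the activated malonate only, because the vinylogous carbonate ester cannot stabilise the carbanion needed for decarboxylation.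

Step 13
Reactants: 23 methyl (2R,3R,4S)-3-[(benzyloxy)methyl]-4-(2-methoxy-2-oxoethyl)-2-methyl-3,4-dihydro-2H-pyran-5-carboxylate
Product: 25 2-[(2R,3R,4S)-3-[(benzyloxy)methyl]-5-(methoxycarbonyl)-2-methyl-3,4-dihydro-2H-pyran-4-yl]acetic acid, via lithium carboxylate 24 (not isolated)
Conditions: LiOH·H2O (1.3 equiv), THF/H2O 3:1, 0 °C; 1 M HCl to pH 3
Reagents that add atoms: lithium hydroxide, [Li+].[OH-]
Why: Chemoselective saponification, since the isolated aliphatic ester is far more electrophilic than the β-alkoxyacrylate ester, which is deactivated by the ring oxygen.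

Step 14
Reactants: 26 (3,4-dihydroxyphenyl)acetic acid
Product: 27 benzyl [3,4-bis(benzyloxy)phenyl]acetate
Conditions: BnBr (3.5 equiv), K2CO3 (4 equiv), DMF, 60 °C
Reagents that add atoms: benzyl bromide, BrCc1ccccc1
Why: Williamson etherification of both phenols and SN2 alkylation of the carboxylate protect all three acidic OH groups in one operation.

Step 15
Reactants: 27 benzyl [3,4-bis(benzyloxy)phenyl]acetate
Product: 28 2-[3,4-bis(benzyloxy)phenyl]ethan-1-ol
Conditions: LiAlH4 (1.2 equiv), THF, 0 °C; H2O, 15% NaOH work-up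
Reagents that add atoms: none
Why: Hydride reduction of the ester to the primary alcohol leaves the aryl benzyl ethers untouched.

Step 16
Reactants: 25 2-[(2R,3R,4S)-3-[(benzyloxy)methyl]-5-(methoxycarbonyl)-2-methyl-3,4-dihydro-2H-pyran-4-yl]acetic acid; 28 2-[3,4-bis(benzyloxy)phenyl]ethan-1-ol
Product: 29 methyl (2R,3R,4S)-3-[(benzyloxy)methyl]-4-(2-{2-[3,4-bis(benzyloxy)phenyl]ethoxy}-2-oxoethyl)-2-methyl-3,4-dihydro-2H-pyran-5-carboxylate
Conditions: DCC (1.2 equiv), DMAP (0.1 equiv), CH2Cl2, 0 → 25 °C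
Reagents that add atoms: none
Why: Steglich esterification (carbodiimide activation with DMAP acyl transfer) joins the acid and the primary alcohol under neutral conditions that spare the enol ether and the stereocentres.

Step 17
Reactants: 29 methyl (2R,3R,4S)-3-[(benzyloxy)methyl]-4-(2-{2-[3,4-bis(benzyloxy)phenyl]ethoxy}-2-oxoethyl)-2-methyl-3,4-dihydro-2H-pyran-5-carboxylate
Product: 30 methyl (2R,3R,4S)-4-{2-[2-(3,4-dihydroxyphenyl)ethoxy]-2-oxoethyl}-3-(hydroxymethyl)-2-methyl-3,4-dihydro-2H-pyran-5-carboxylate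
Conditions: H2 (1 atm), Pd/C (10 wt %), EtOAc, 25 °C
Reagents that add atoms: none
Why: Catalytic hydrogenolysis cleaves the three O-benzyl groups while the trisubstituted β-alkoxyacrylate alkene is hydrogenated much more slowly, and the neutral medium avoids lactonisation of the freed hydroxymethyl group onto the side-chain ester.

**Compound list**
1 | (4S)-4-benzyl-1,3-oxazolidin-2-one | O=C1N[C@@H](Cc2ccccc2)CO1 | starting material
2 | (2E)-but-2-enoyl chloride | C/C=C/C(Cl)=O | starting material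
3 | lithium (4S)-4-benzyl-2-oxo-1,3-oxazolidin-3-ide | [Li+].O=C1[N-][C@@H](Cc2ccccc2)CO1 | intermediate (not isolated)
4 | (4S)-4-benzyl-3-[(2E)-but-2-enoyl]-1,3-oxazolidin-2-one | C/C=C/C(=O)N1C(=O)OC[C@@H]1Cc1ccccc1 | intermediate
5 | acetaldehyde | CC=O | starting material
6 | (4S)-4-benzyl-3-[(1Z)-1-[(dibutylboranyl)oxy]buta-1,3-dien-1-yl]-1,3-oxazolidin-2-one | C=C/C=C(\OB(CCCC)CCCC)N1C(=O)OC[C@@H]1Cc1ccccc1 | intermediate (not isolated)
7 | (4S)-4-benzyl-3-[(2S,3R)-3-[(dibutylboranyl)oxy]-2-ethenylbutanoyl]-1,3-oxazolidin-2-one | CCCCB(CCCC)O[C@H](C)[C@@H](C(=O)N1C(=O)OC[C@@H]1Cc1ccccc1)C=C | intermediate (not isolated)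
8 | (4S)-4-benzyl-3-[(2S,3R)-2-ethenyl-3-hydroxybutanoyl]-1,3-oxazolidin-2-one | O[C@H](C)[C@@H](C(=O)N1C(=O)OC[C@@H]1Cc1ccccc1)C=C | intermediate
9 | (4S)-4-benzyl-3-[(2S,3R)-3-[(tert-butyldimethylsilyl)oxy]-2-ethenylbutanoyl]-1,3-oxazolidin-2-one | CC(C)(C)[Si](C)(C)O[C@H](C)[C@@H](C(=O)N1C(=O)OC[C@@H]1Cc1ccccc1)C=C | intermediate
10 | (2R,3R)-3-[(tert-butyldimethylsilyl)oxy]-2-ethenylbutan-1-ol | CC(C)(C)[Si](C)(C)O[C@H](C)[C@@H](CO)C=C | intermediate
11 | {[(2R,3R)-3-[(benzyloxy)methyl]pent-4-en-2-yl]oxy}(tert-butyl)dimethylsilane | CC(C)(C)[Si](C)(C)O[C@H](C)[C@@H](COCc1ccccc1)C=C | intermediate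
12 | (2R,3R)-3-[(benzyloxy)methyl]pent-4-en-2-ol | O[C@H](C)[C@@H](COCc1ccccc1)C=C | intermediate
13 | prop-2-enoyl chloride | C=CC(Cl)=O | starting material
14 | (2R,3R)-3-[(benzyloxy)methyl]pent-4-en-2-yl prop-2-enoate | C=CC(=O)O[C@H](C)[C@@H](COCc1ccccc1)C=C | intermediate
15 | (5R,6R)-5-[(benzyloxy)methyl]-6-methyl-5,6-dihydro-2H-pyran-2-one | O=C1O[C@H](C)[C@@H](COCc2ccccc2)C=C1 | intermediate
16 | dimethyl propanedioate | COC(=O)CC(=O)OC | starting material
17 | dimethyl 2-[(2R,3R,4R)-3-[(benzyloxy)methyl]-2-methyl-6-oxooxan-4-yl]propanedioate | O=C1O[C@H](C)[C@@H](COCc2ccccc2)[C@H](C(C(=O)OC)C(=O)OC)C1 | intermediate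
18 | methyl formate | COC=O | starting material
19 | disodium salt of 20 (formyl-lactone enolate and malonate enolate; ring stereocentres as in 17) | O=C1O[C@H](C)[C@@H](COCc2ccccc2)[C@H](C(C(=O)OC)=C([O-])OC)C1=C[O-].[Na+].[Na+] | intermediate (not isolated)
20 | dimethyl 2-[(2R,3R,4R)-3-[(benzyloxy)methyl]-5-(hydroxymethylidene)-2-methyl-6-oxooxan-4-yl]propanedioate | O=C1O[C@H](C)[C@@H](COCc2ccccc2)[C@H](C(C(=O)OC)C(=O)OC)C1=CO | intermediate
21 | dimethyl 2-[(2R,3R,4S)-3-[(benzyloxy)methyl]-6-methoxy-5-(methoxycarbonyl)-2-methyloxan-4-yl]propanedioate (epimer mixture at C5 and C6) | COC1O[C@H](C)[C@@H](COCc2ccccc2)[C@H](C(C(=O)OC)C(=O)OC)C1C(=O)OC | intermediate (not isolated)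
22 | dimethyl 2-[(2R,3R,4R)-3-[(benzyloxy)methyl]-5-(methoxycarbonyl)-2-methyl-3,4-dihydro-2H-pyran-4-yl]propanedioate | COC(=O)C1=CO[C@H](C)[C@@H](COCc2ccccc2)[C@@H]1C(C(=O)OC)C(=O)OC | intermediate
23 | methyl (2R,3R,4S)-3-[(benzyloxy)methyl]-4-(2-methoxy-2-oxoethyl)-2-methyl-3,4-dihydro-2H-pyran-5-carboxylate | COC(=O)C1=CO[C@H](C)[C@@H](COCc2ccccc2)[C@@H]1CC(=O)OC | intermediate
24 | lithium 2-[(2R,3R,4S)-3-[(benzyloxy)methyl]-5-(methoxycarbonyl)-2-methyl-3,4-dihydro-2H-pyran-4-yl]acetate | COC(=O)C1=CO[C@H](C)[C@@H](COCc2ccccc2)[C@@H]1CC(=O)[O-].[Li+] | intermediate (not isolated)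
25 | 2-[(2R,3R,4S)-3-[(benzyloxy)methyl]-5-(methoxycarbonyl)-2-methyl-3,4-dihydro-2H-pyran-4-yl]acetic acid | COC(=O)C1=CO[C@H](C)[C@@H](COCc2ccccc2)[C@@H]1CC(=O)O | intermediate
26 | (3,4-dihydroxyphenyl)acetic acid | OC(=O)Cc1ccc(O)c(O)c1 | starting material
27 | benzyl [3,4-bis(benzyloxy)phenyl]acetate | O=C(Cc1ccc(OCc2ccccc2)c(OCc2ccccc2)c1)OCc1ccccc1 | intermediate
28 | 2-[3,4-bis(benzyloxy)phenyl]ethan-1-ol | OCCc1ccc(OCc2ccccc2)c(OCc2ccccc2)c1 | intermediate
29 | methyl (2R,3R,4S)-3-[(benzyloxy)methyl]-4-(2-{2-[3,4-bis(benzyloxy)phenyl]ethoxy}-2-oxoethyl)-2-methyl-3,4-dihydro-2H-pyran-5-carboxylate | COC(=O)C1=CO[C@H](C)[C@@H](COCc2ccccc2)[C@@H]1CC(=O)OCCc1ccc(OCc2ccccc2)c(OCc2ccccc2)c1 | intermediate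
30 | methyl (2R,3R,4S)-4-{2-[2-(3,4-dihydroxyphenyl)ethoxy]-2-oxoethyl}-3-(hydroxymethyl)-2-methyl-3,4-dihydro-2H-pyran-5-carboxylate | COC(=O)C1=CO[C@H](C)[C@@H](CO)[C@@H]1CC(=O)OCCc1ccc(O)c(O)c1 | target

**Totals**
Total step count: 17.
Longest linear sequence: 15 steps (steps 1–13, 16 and 17, from 1 to 30); steps 14–15 form the two-step side branch to 28.

**Steps most likely to fail, with fallbacks**

Step 9 (Michael addition; risk of slow conversion or incomplete trans selectivity). The fallback sets out from 15 and comes back at 25. The malonate is replaced by an allyl group, a non-enolisable masked CH2CO2H, introduced by irreversible organocopper conjugate allylation (allylmagnesium bromide, CuBr·SMe2, TMSCl, THF, −78 °C) anti to the CH2OBn group. This gives (4R,5R,6R)-5-[(benzyloxy)methyl]-6-methyl-4-(prop-2-en-1-yl)oxan-2-one F1. Claisen formylation (NaH, HCO2Me, THF) is now unambiguous and passes through sodium [(4S,5R,6R)-5-[(benzyloxy)methyl]-6-methyl-2-oxo-4-(prop-2-en-1-yl)oxan-3-ylidene]methanolate F2, which on acidification gives (4S,5R,6R)-5-[(benzyloxy)methyl]-3-(hydroxymethylidene)-6-methyl-4-(prop-2-en-1-yl)oxan-2-one F3. Methanolic HCl converts this into methyl (4S,5R,6R)-5-[(benzyloxy)methyl]-2-methoxy-6-methyl-4-(prop-2-en-1-yl)oxane-3-carboxylate F4, which loses methanol with TsOH·H2O in hot toluene to give methyl (2R,3R,4S)-3-[(benzyloxy)methyl]-2-methyl-4-(prop-2-en-1-yl)-3,4-dihydro-2H-pyran-5-carboxylate F5. OsO4 (cat.), NaIO4 and 2,6-lutidine in dioxane/water cleave only the terminal alkene to methyl (2R,3R,4S)-3-[(benzyloxy)methyl]-2-methyl-4-(2-oxoethyl)-3,4-dihydro-2H-pyran-5-carboxylate F6. Oxidation with NaClO2, NaH2PO4 and 2-methylbut-2-ene in t-BuOH/water then gives acid 25, and the route resumes at step 16.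

Step 10 (formylation of the lactone in the presence of the malonate; risk of low conversion or side reactions of the bis-enolate). The fallback sets out from 17 and comes back at 22. The base-mediated Claisen condensation is replaced by neutral aminomethylenation with tert-butoxybis(dimethylamino)methane (toluene, 80 °C). The malonate carbon carries a single hydrogen and cannot condense, so only the lactone CH2 reacts, giving dimethyl 2-[(2R,3R,4R)-3-[(benzyloxy)methyl]-5-[(dimethylamino)methylidene]-2-methyl-6-oxooxan-4-yl]propanedioate F7. Methanolic HCl then effects the same ring switch through acetal 21 with loss of dimethylamine, and TsOH·H2O in toluene gives 22.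

Step 17 (global hydrogenolysis; risk of slow cleavage of the alkyl benzyl ether or reduction of the enol ether alkene). The fallback sets out from 29 and comes back at 30. Reductive cleavage is abandoned for Lewis-acid dealkylation with a cation scavenger (BCl3, pentamethylbenzene, CH2Cl2, −78 °C, cold MeOH quench), which removes all three benzyl groups without hydrogen and leaves alkenes and esters untouched. It makes no new intermediate.

**Further compounds**
F1 | step 9 | (4R,5R,6R)-5-[(benzyloxy)methyl]-6-methyl-4-(prop-2-en-1-yl)oxan-2-one | O=C1O[C@H](C)[C@@H](COCc2ccccc2)[C@H](CC=C)C1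
F2 | step 9 | sodium [(4S,5R,6R)-5-[(benzyloxy)methyl]-6-methyl-2-oxo-4-(prop-2-en-1-yl)oxan-3-ylidene]methanolate (not isolated) | O=C1O[C@H](C)[C@@H](COCc2ccccc2)[C@H](CC=C)C1=C[O-].[Na+]
F3 | step 9 | (4S,5R,6R)-5-[(benzyloxy)methyl]-3-(hydroxymethylidene)-6-methyl-4-(prop-2-en-1-yl)oxan-2-one | O=C1O[C@H](C)[C@@H](COCc2ccccc2)[C@H](CC=C)C1=CO
F4 | step 9 | methyl (4S,5R,6R)-5-[(benzyloxy)methyl]-2-methoxy-6-methyl-4-(prop-2-en-1-yl)oxane-3-carboxylate (epimer mixture at C2 and C3, not isolated) | COC1O[C@H](C)[C@@H](COCc2ccccc2)[C@H](CC=C)C1C(=O)OC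
F5 | step 9 | methyl (2R,3R,4S)-3-[(benzyloxy)methyl]-2-methyl-4-(prop-2-en-1-yl)-3,4-dihydro-2H-pyran-5-carboxylate | COC(=O)C1=CO[C@H](C)[C@@H](COCc2ccccc2)[C@@H]1CC=C
F6 | step 9 | methyl (2R,3R,4S)-3-[(benzyloxy)methyl]-2-methyl-4-(2-oxoethyl)-3,4-dihydro-2H-pyran-5-carboxylate | COC(=O)C1=CO[C@H](C)[C@@H](COCc2ccccc2)[C@@H]1CC=O
F7 | step 10 | dimethyl 2-[(2R,3R,4R)-3-[(benzyloxy)methyl]-5-[(dimethylamino)methylidene]-2-methyl-6-oxooxan-4-yl]propanedioate | O=C1O[C@H](C)[C@@H](COCc2ccccc2)[C@H](C(C(=O)OC)C(=O)OC)C1=CN(C)C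
F0 | step 17 | none | none
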